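**Plan**

Ring numbering used below: C1 carries the ester oxygen, C2(isopropyl)=C3, C4=C5(methyl), C6–C8 are CH2, C9 is C(CH3)OH, C10 is CH2.
Retrosynthesis: cut the aryl–C(=O) bond (aryllithium + cyclic carbonate), then the carbonate to the cis-1,3-diol, then the ring at the diene σ-bond C3–C4 (Pd alkenyl–alkenyl coupling), then the C9–O/C10–H pair back to a threo epoxy alcohol and a divinyl carbinol, and last C1–C10 (alkenylzinc + aldehyde). This leaves a C9 diiodide from hepta-1,6-diyne and a C6 bromoenal from propargyl alcohol.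
Forward: the open chain is joined first (C9 + C6), both stereocentres are set on the chain, the ten-membered ring is closed at C3–C4, and the 1,3-dioxan-2-one ring is put on last and opened again in the key step.
Stereochemistry: C1 from a (−)-MIB-catalysed alkenylzinc addition; C9 from an A(1,3)-controlled, hydroxyl-directed epoxidation followed by hydride opening; 4E from syn-carboalumination and 2Z from anti-carbomagnesiation.
Feature used by the key event: the ester oxygen on C1 and the tertiary hydroxyl on C9 are cis-1,3 across C10 (the (1S,9S) isomer is the syn diol), so both oxygens fit into one six-membered 1,3-dioxan-2-one ring whose carbonyl carbon is the future ester carbon. The aryllithium forms the aryl–C(=O) bond on that carbon and the ring releases the tertiary alcohol.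

Key step: step 9

**Route**

Step 1
Reactants: 1 hepta-1,6-diyne
Product: 3 (1E,6E)-1,7-diiodo-2,6-dimethylhepta-1,6-diene, via bis(dimethylalumino)diene 2 (not isolated)
Conditions: Me3Al (5 equiv), Cp2ZrCl2 (0.5 equiv), CH2Cl2, 0 °C to rt; then I2, THF, −30 to 0 °C
Reagents that add atoms: trimethylaluminium C[Al](C)C; iodine II
Why: Zirconium-catalysed syn-carboalumination (Negishi) adds methyl and aluminium cis across each terminal alkyne with aluminium on the terminal carbon, and iodinolysis of the C–Al bonds with retention should give both (E)-2-methylalkenyl iodides.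

Step 2
Reactants: 4 prop-2-yn-1-ol
Product: 6 (2Z)-3-bromo-2-(propan-2-yl)prop-2-en-1-ol, via alkenylmagnesium chelate 5 (not isolated)
Conditions: i-PrMgCl (2.5 equiv), CuI (10 mol %), THF, −10 °C to rt; then NBS, −78 to 0 °C; aq NH4Cl
Reagents that add atoms: isopropylmagnesium chloride CC(C)[Mg]Cl; N-bromosuccinimide O=C1CCC(=O)N1Br
Why: Copper-catalysed anti-carbomagnesiation of the propargylic alkoxide places isopropyl on C2 and magnesium on C3 cis to the CH2O group in a five-membered chelate, and bromination of the C–Mg bond with retention should give the Z bromide.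

Step 3
Reactants: 6 (2Z)-3-bromo-2-(propan-2-yl)prop-2-en-1-ol
Product: 7 (2Z)-3-bromo-2-(propan-2-yl)prop-2-enal
Conditions: activated MnO2 (15 equiv), CH2Cl2, rt
Reagents that add atoms: none
Why: Allylic oxidation with activated MnO2 runs under neutral heterogeneous conditions, which should leave the Z geometry and the C–Br bond untouched.

Step 4
Reactants: 3 (1E,6E)-1,7-diiodo-2,6-dimethylhepta-1,6-diene; 7 (2Z)-3-bromo-2-(propan-2-yl)prop-2-enal
Product: 10 (1Z,3S,4E,9E)-1-bromo-10-iodo-5,9-dimethyl-2-(propan-2-yl)deca-1,4,9-trien-3-ol, via alkenyllithium 8 (not isolated), via ethyl(alkenyl)zinc 9 (not isolated)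
Conditions: 3 (4 equiv), t-BuLi (2.6 equiv), Et2O, −78 °C; ZnBr2 then Et2Zn, −78 to 0 °C; TEEDA, (−)-MIB (10 mol %), then 7 (1 equiv), toluene, 0 °C; aq NH4Cl
Reagents that add atoms: none
Why: Iodine–lithium exchange at one terminus of 3 (used in excess and recovered), transmetalation to zinc and amino-alcohol-catalysed enantioselective alkenylzinc 1,2-addition should give the carbinol; (−)-MIB directs the alkenyl group to the Si face of the aldehyde, which sets C3 as S, while TEEDA ties up lithium halide and suppresses the racemic background addition.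

Step 5
Reactants: 10 (1Z,3S,4E,9E)-1-bromo-10-iodo-5,9-dimethyl-2-(propan-2-yl)deca-1,4,9-trien-3-ol
Product: 11 (1R,2Z)-3-bromo-1-[(2S,3S)-3-[(4E)-5-iodo-4-methylpent-4-en-1-yl]-3-methyloxiran-2-yl]-2-(propan-2-yl)prop-2-en-1-ol
Conditions: mCPBA (1.2 equiv), NaHCO3, CH2Cl2, −20 to 0 °C
Reagents that add atoms: meta-chloroperoxybenzoic acid OOC(=O)c1cccc(Cl)c1
Why: In this hydroxyl-directed Prilezhaev epoxidation, A(1,3) strain between the C3 substituents and the C5 methyl that is cis to C3 holds the C3–H bond in the alkene plane, so the hydrogen-bonded peracid should attack the C4=C5 face on the side of the hydroxyl (threo product) and set both oxirane carbons as S, while the two halogen-bearing alkenes are deactivated.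

Step 6
Reactants: 11 (1R,2Z)-3-bromo-1-[(2S,3S)-3-[(4E)-5-iodo-4-methylpent-4-en-1-yl]-3-methyloxiran-2-yl]-2-(propan-2-yl)prop-2-en-1-ol
Product: 12 (1Z,3S,5S,9E)-1-bromo-10-iodo-5,9-dimethyl-2-(propan-2-yl)deca-1,9-diene-3,5-diol
Conditions: Red-Al (3 equiv), THF, −20 to 0 °C; Rochelle salt
Reagents that add atoms: none
Why: In this regioselective reductive opening of a 2,3-epoxy alcohol, the alkoxyaluminate delivers hydride to the epoxide CH next to the carbinol and not to the fully substituted carbon, so the tertiary C–O bond keeps its configuration and the syn-1,3-diol (3S,5S) should result.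

Step 7
Reactants: 12 (1Z,3S,5S,9E)-1-bromo-10-iodo-5,9-dimethyl-2-(propan-2-yl)deca-1,9-diene-3,5-diol
Product: 14 (1S,3S,4Z,6E)-1,7-dimethyl-4-(propan-2-yl)cyclodeca-4,6-diene-1,3-diol, via alkenylstannane 13 (not isolated)
Conditions: Pd(PPh3)4 (15 mol %), Me3SnSnMe3 (1.0 equiv), 1,4-dioxane (0.05 M), 50 °C; then dilution to 2 mM, 100 °C
Reagents that add atoms: none
Why: In this Stille–Kelly coupling, palladium-catalysed stannylation with hexamethylditin should occur first at the unhindered alkenyl iodide, and at higher temperature and dilution oxidative addition into the alkenyl bromide followed by intramolecular Stille coupling should join C1 and C10 of the chain into the ten-membered ring with retention of both alkene geometries (4Z,6E).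

Step 8
Reactants: 14 (1S,3S,4Z,6E)-1,7-dimethyl-4-(propan-2-yl)cyclodeca-4,6-diene-1,3-diol
Product: 16 (1S,2Z,4E,9S)-5,9-dimethyl-2-(propan-2-yl)-10,12-dioxabicyclo[7.3.1]trideca-2,4-dien-11-one, via imidazole-1-carboxylate 15 (not isolated)
Conditions: CDI (1.5 equiv), THF, rt; then DBU (cat.), 40 °C
Reagents that add atoms: 1,1'-carbonyldiimidazole O=C(n1ccnc1)n1ccnc1
Why: In this diol carbonylation with CDI, the secondary hydroxyl is acylated first and the tertiary hydroxyl, cis-1,3 to it on the ring, should displace imidazole under DBU catalysis to close the six-membered carbonate without touching either C–O stereocentre.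

Step 9
Reactants: 16 (1S,2Z,4E,9S)-5,9-dimethyl-2-(propan-2-yl)-10,12-dioxabicyclo[7.3.1]trideca-2,4-dien-11-one; 17 (4-bromophenoxy)(tert-butyl)dimethylsilane
Product: 20 (1S,2Z,4E,9S)-9-hydroxy-5,9-dimethyl-2-(propan-2-yl)cyclodeca-2,4-dien-1-yl 4-[(tert-butyldimethylsilyl)oxy]benzoate, via aryllithium 18 (not isolated), via lithium hemiorthoester alkoxide 19 (not isolated)
Conditions: 17 (1.4 equiv), n-BuLi (1.3 equiv), THF, −78 °C; then 16, −78 °C; AcOH, −78 °C to rt
Reagents that add atoms: none
Why: The aryllithium adds to the carbonyl carbon of the six-membered 1,3-dioxan-2-one to give the lithium hemiorthoester alkoxide 19, which stays closed at −78 °C and is therefore not open to a second addition. Protonation with acetic acid lets the hemiorthoester collapse by loss of the more basic and more hindered tertiary oxygen on C9, which leaves the aroyl group on the secondary allylic oxygen of C1 and frees the tertiary hydroxyl. The closest known reaction type is the opening of five-membered cyclic carbonates of secondary/tertiary 1,2-diols by aryllithium reagents to the secondary benzoate and the free tertiary alcohol. No ring is closed (the dioxanone ring is opened) and no stereocentre is formed, because only C(=O)–O and C(=O)–aryl bonds change and C1 and C9 keep the configuration set in steps 4 and 5. The step needs mono-addition and collapse toward the secondary ester; the first should be secured by the low temperature, the near-stoichiometric charge and the electron-rich, hindered product ester, the second by the steric preference for an ester on the secondary oxygen, toward which any tertiary ester would also drain by 1,3-acyl shift through the same six-membered intermediate.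

Step 10
Reactants: 20 (1S,2Z,4E,9S)-9-hydroxy-5,9-dimethyl-2-(propan-2-yl)cyclodeca-2,4-dien-1-yl 4-[(tert-butyldimethylsilyl)oxy]benzoate
Product: 21 (1S,2Z,4E,9S)-9-hydroxy-5,9-dimethyl-2-(propan-2-yl)cyclodeca-2,4-dien-1-yl 4-hydroxybenzoate
Conditions: TBAF (1.1 equiv), AcOH (1.1 equiv), THF, 0 °C
Reagents that add atoms: none
Why: Fluoride-mediated desilylation of the aryl silyl ether is fast at 0 °C and is buffered with acetic acid so that the phenoxide cannot attack the ester or promote acyl migration, which should give the target.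

**Compound list**

1 | hepta-1,6-diyne | C#CCCCC#C | starting material
2 | (1E,6E)-(2,6-dimethylhepta-1,6-diene-1,7-diyl)bis(dimethylalumane) | C[Al](C)/C=C(C)/CCC/C(C)=C/[Al](C)C | intermediate
3 | (1E,6E)-1,7-diiodo-2,6-dimethylhepta-1,6-diene | I/C=C(C)/CCC/C(C)=C/I | intermediate
4 | prop-2-yn-1-ol | C#CCO | starting material
5 | chloromagnesium (2Z)-3-(chloromagnesio)-2-(propan-2-yl)prop-2-en-1-olate | Cl[Mg]/C=C(/C(C)C)CO[Mg]Cl | intermediate
6 | (2Z)-3-bromo-2-(propan-2-yl)prop-2-en-1-ol | OC/C(C(C)C)=C\Br | intermediate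
7 | (2Z)-3-bromo-2-(propan-2-yl)prop-2-enal | O=C/C(C(C)C)=C\Br | intermediate
8 | [(1E,6E)-7-iodo-2,6-dimethylhepta-1,6-dien-1-yl]lithium | [Li]/C=C(C)/CCC/C(C)=C/I | intermediate
9 | ethyl[(1E,6E)-7-iodo-2,6-dimethylhepta-1,6-dien-1-yl]zinc | CC[Zn]/C=C(C)/CCC/C(C)=C/I | intermediate
10 | (1Z,3S,4E,9E)-1-bromo-10-iodo-5,9-dimethyl-2-(propan-2-yl)deca-1,4,9-trien-3-ol | I/C=C(C)/CCC/C(C)=C/[C@H](O)/C(C(C)C)=C\Br | intermediate
11 | (1R,2Z)-3-bromo-1-[(2S,3S)-3-[(4E)-5-iodo-4-methylpent-4-en-1-yl]-3-methyloxiran-2-yl]-2-(propan-2-yl)prop-2-en-1-ol | Br\C=C(C(C)C)/[C@@H](O)[C@@H]1O[C@@]1(C)CCC/C(C)=C/I | intermediate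
12 | (1Z,3S,5S,9E)-1-bromo-10-iodo-5,9-dimethyl-2-(propan-2-yl)deca-1,9-diene-3,5-diol | Br\C=C(C(C)C)/[C@@H](O)C[C@@](C)(O)CCC/C(C)=C/I | intermediate
13 | (1Z,3S,5S,9E)-1-bromo-5,9-dimethyl-2-(propan-2-yl)-10-(trimethylstannyl)deca-1,9-diene-3,5-diol | Br\C=C(C(C)C)/[C@@H](O)C[C@@](C)(O)CCC/C(C)=C/[Sn](C)(C)C | intermediate
14 | (1S,3S,4Z,6E)-1,7-dimethyl-4-(propan-2-yl)cyclodeca-4,6-diene-1,3-diol | C/C1=C\C=C(\C(C)C)[C@@H](O)C[C@@](C)(O)CCC1 | intermediate
15 | (1S,2Z,4E,9S)-9-hydroxy-5,9-dimethyl-2-(propan-2-yl)cyclodeca-2,4-dien-1-yl 1H-imidazole-1-carboxylate | C/C1=C\C=C(\C(C)C)[C@@H](OC(=O)n2ccnc2)C[C@@](C)(O)CCC1 | intermediate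
16 | (1S,2Z,4E,9S)-5,9-dimethyl-2-(propan-2-yl)-10,12-dioxabicyclo[7.3.1]trideca-2,4-dien-11-one | C/C1=C\C=C(\C(C)C)[C@@H]2C[C@](C)(CCC1)OC(=O)O2 | intermediate
17 | (4-bromophenoxy)(tert-butyl)dimethylsilane | CC(C)(C)[Si](C)(C)Oc1ccc(Br)cc1 | starting material
18 | {4-[(tert-butyldimethylsilyl)oxy]phenyl}lithium | CC(C)(C)[Si](C)(C)Oc1ccc([Li])cc1 | intermediate
19 | lithium (1S,2Z,4E,9S)-11-{4-[(tert-butyldimethylsilyl)oxy]phenyl}-5,9-dimethyl-2-(propan-2-yl)-10,12-dioxabicyclo[7.3.1]trideca-2,4-dien-11-olate | C/C1=C\C=C(\C(C)C)[C@@H]2C[C@](C)(CCC1)OC([O-])(c1ccc(O[Si](C)(C)C(C)(C)C)cc1)O2.[Li+] | intermediate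
20 | (1S,2Z,4E,9S)-9-hydroxy-5,9-dimethyl-2-(propan-2-yl)cyclodeca-2,4-dien-1-yl 4-[(tert-butyldimethylsilyl)oxy]benzoate | C/C1=C\C=C(\C(C)C)[C@@H](OC(=O)c2ccc(O[Si](C)(C)C(C)(C)C)cc2)C[C@@](C)(O)CCC1 | intermediate
21 | (1S,2Z,4E,9S)-9-hydroxy-5,9-dimethyl-2-(propan-2-yl)cyclodeca-2,4-dien-1-yl 4-hydroxybenzoate | C/C1=C\C=C(\C(C)C)[C@@H](OC(=O)c2ccc(O)cc2)C[C@@](C)(O)CCC1 | target

**Step count and risks**

Total step count: 10. Longest linear sequence: 9 steps (from prop-2-yn-1-ol 4 through steps 2–10).

Steps most likely to fail: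

1. Step 7. Intermolecular coupling (oligomer formation) may outrun closure of the strained ten-membered ring, and stannylation of both halides or protodestannylation may stop the sequence after the first stage. The fallback separates metalation from ring closure and changes the nucleophile to boron. It sets out from 12: Miyaura borylation of the alkenyl iodide only (PdCl2(dppf), B2pin2, KOAc, toluene, 50 °C) would give the isolated alkenylboronate (1Z,3S,5S,9E)-1-bromo-5,9-dimethyl-2-(propan-2-yl)-10-(4,4,5,5-tetramethyl-1,3,2-dioxaborolan-2-yl)deca-1,9-diene-3,5-diol F1. A Suzuki–Miyaura macrocyclisation of F1 onto its own alkenyl bromide (PdCl2(dppf), Cs2CO3, THF/H2O, 2 mM, 60 °C) would then return to the route at 14.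

2. Step 9. A second addition of the aryllithium to the ester carbonyl (over-addition to the diaryl ketone) or collapse of the adduct toward the tertiary ester may erode the yield. The fallback builds the same aryl–C(=O) bond on palladium instead of by carbanion addition. It sets out from 14: Pd-catalysed alkoxycarbonylation of tert-butyl(4-iodophenoxy)dimethylsilane under CO (Pd(OAc)2, Xantphos, Et3N, toluene, 80 °C), in which the aroyl-palladium species is intercepted by the secondary hydroxyl only, would return to the route at 20 without any new compound (entry F0).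

3. Step 4. Background addition through lithium- or zinc-halide-activated pathways may lower the facial selectivity, the bromoenal may isomerise from Z to E, and metalation of both termini of 3 may give bis-adducts. The fallback sets the carbinol configuration by reagent-controlled reduction instead of addition. It sets out from 3 and 7: plain addition of alkenyllithium 8 (from 3 as in step 4) to 7 in THF at −78 °C would give the racemic carbinol rac-(1Z,4E,9E)-1-bromo-10-iodo-5,9-dimethyl-2-(propan-2-yl)deca-1,4,9-trien-3-ol F2. Dess–Martin oxidation would give the divinyl ketone (1Z,4E,9E)-1-bromo-10-iodo-5,9-dimethyl-2-(propan-2-yl)deca-1,4,9-trien-3-one F3. CBS reduction of F3 with the (R)-methyl oxazaborolidine and catecholborane at −78 °C, with the α-branched bromoalkenyl group acting as the large substituent, would return to the route at 10.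

**Further compounds**

F1 | step 7 | (1Z,3S,5S,9E)-1-bromo-5,9-dimethyl-2-(propan-2-yl)-10-(4,4,5,5-tetramethyl-1,3,2-dioxaborolan-2-yl)deca-1,9-diene-3,5-diol | Br\C=C(C(C)C)/[C@@H](O)C[C@@](C)(O)CCC/C(C)=C/B1OC(C)(C)C(C)(C)O1
F0 | step 9 | none | none
F2 | step 4 | rac-(1Z,4E,9E)-1-bromo-10-iodo-5,9-dimethyl-2-(propan-2-yl)deca-1,4,9-trien-3-ol | I/C=C(C)/CCC/C(C)=C/C(O)/C(C(C)C)=C\Br
F3 | step 4 | (1Z,4E,9E)-1-bromo-10-iodo-5,9-dimethyl-2-(propan-2-yl)deca-1,4,9-trien-3-one | I/C=C(C)/CCC/C(C)=C/C(=O)/C(C(C)C)=C\Br
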